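Reckon the leftover first. If each target takes one coupling partner, then with c(coupling partner) at 0.117 M against c(substrate) at 0.13 M, the partner is the limiting reagent. So 10.0% of the substrate stays over and target is capped at 90.0%.

| setting | Wednesday's | Saturday's | Tuesday's | south | north-east |
|---|---|---|---|---|---|
| substrate | 0.13 M | 0.13 M | 0.065 M | 0.13 M | 0.13 M |
| coupling partner | 0.117 M | 0.117 M | 0.117 M | 0.117 M | 0.117 M |
| free catalyst | 0.060 mM | 0.24 mM | 0.12 mM | 0.12 mM | 0.12 mM |
| remark | run made earlier | run made earlier | run made earlier |  |  |
| time |  |  |  | 2.0 h | 4.0 h |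

| run | time / min | substrate / % | catalyst intermediate C / % | target / % | catalyst intermediate D / % | catalyst intermediate A / % |
|---|---|---|---|---|---|---|
| Wednesday's | 30.0 | 91.0 | 0 | 9.9 | 0.6 | 0 |
| Wednesday's | 60.0 | 80.7 | 0 | 21.7 | 0 | 2.4 |
| Wednesday's | 90.0 | 70.6 | 0 | 29.5 | 0 | 0 |
| Wednesday's | 120 | 62.3 | 0 | 35.4 | 1.2 | 0 |
| Saturday's | 10.0 | 85.1 | 0 | 15.6 | 3.0 | 0.6 |
| Saturday's | 20.0 | 74.9 | 1.0 | 27.4 | 0 | 0 |
| Saturday's | 50.0 | 44.2 | 1.2 | 52.7 | 0 | 0.7 |
| Saturday's | 120 | 13.3 | 0.7 | 85.9 | 0 | 0 |
| Tuesday's | 10.0 | 87.3 | 1.0 | 12.3 | 0 | 0.6 |
| Tuesday's | 20.0 | 80.5 | 0 | 21.0 | 0 | 0 |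
| Tuesday's | 50.0 | 53.5 | 1.9 | 43.1 | 1.7 | 0 |
| Tuesday's | 120 | 20.5 | 0.1 | 78.5 | 0.5 | 0 |

(scatter of a reading: 1 percentage point)

- the numbers in the tables scatter with a standard deviation of 1 percentage point

- which of these there is most of at the end, counted by the substrate in it, south (catalyst intermediate A / substrate / catalyst intermediate D / target / catalyst intermediate C)
- which of these there is most of at the end, counted by the substrate in it, north-east (catalyst intermediate A / substrate / catalyst intermediate D / target / catalyst intermediate C)
- amount of the one of these that there is most of at the end, in percent of the substrate charged, south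
- amount of the one of these that there is most of at the end, in percent of the substrate charged, north-east

Now carry one quantity: the catalyst dose, charged c(free catalyst) times time, compared at fixed charges of substrate and coupling partner. For south it is 0.240 mM·h. Test it on the runs: Wednesday's run at 90.0 min has a dose of 0.0900 mM·h and reads 29.5% target, while Saturday's run at 20.0 min has 0.0800 mM·h and reads 27.4%. On this pair of readings, target follows dose.

South's dose therefore falls at 60.0 min on Saturday's run. Extending Saturday's slope from its readings at 20.0 min and 50.0 min, I expect 61.1% target. North-east's dose of 0.480 mM·h equals Saturday's at 120 min, which reads 85.9%.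

The forecast names target at 61% for south and target at 85% for north-east, on the ground that “Rate scales linearly with catalyst”. Its north-east number lies 0.9 points below mine, which is Saturday's reading.

The flask gives target at 62.0% in south and target at 87.3% in north-east.

    catalyst intermediate D ⇌ free catalyst + target (K = 0.150 M, k = 0.410 /s)
    coupling partner + catalyst intermediate A ⇌ catalyst intermediate B (K = 400 /M, k = 24.0 /M/s)
    catalyst intermediate C ⇌ catalyst intermediate D (K = 8.50, k = 0.480 /s)
    coupling partner → decomposition product (k = 1.90 × 10⁻⁷ /s)
    catalyst intermediate B ⇌ by-product + catalyst intermediate C (K = 0.360 M, k = 4.40 /s)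
    substrate + free catalyst → catalyst intermediate A (k = 3.40 /M/s)

North-east lies 1.4 points from Saturday's reading at equal dose, against a scatter of 1 point. The dose also serves a neighbour flask, the same as south but with 3.0 × 10⁻⁵ M of free catalyst: it has 0.0600 mM·h, the dose of Wednesday's run at 60.0 min, which reads 21.7% target, and that neighbour gives 20.0% target. North-east has not come to rest: it stands below the cap, with 2.9% of its coupling partner free. Left to 40.0 h, it gains 2.6 points to reach 89.9% target, with coupling partner at 0% of its charge and substrate at 10.0%.

(All runs are simulated for substances that don't exist.)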